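**Remark on the chemistry (assumption):** the locants C1–C7 are positional labels of the target (C1 = CH–OMe, C2 = ring CH=, C3 = ring carbon bearing C7, C4 = allylic CH–OH, C5 = CH–OBz, C6 = CH–OH next to C1, C7 = exocyclic CH2). They are kept for every intermediate, and the CIP descriptors in the names refer to these labels.

## Analysis of the target

The target is a single carbocycle, a cyclohex-2-ene (C1–C6, double bond C2=C3) with one exocyclic carbon, the benzoyloxymethyl group C7 on C3. Four contiguous stereocentres C4, C5, C6 and C1 (1S,4S,5R,6R) carry oxygen, and each oxygen is trans to the one on the neighbouring ring carbon, so O1 and O5 lie on one face and O4 and O6 on the other. The five oxygens all differ: a methyl ether at C1, free hydroxyls at C6 and C4, benzoates at C5 and C7. The benzoates sit beside free hydroxyls and migrate or are lost under basic, hydridic or basic-fluoride conditions; the C1 ether and C7 ester are allylic and can ionise or transpose; the alkene forbids hydrogenolysis. The difficulty is therefore the all-trans tetrad on a ring with little intrinsic bias, and the need to tell five oxygens apart. The feature on which the plan rests is that the C2=C3 alkene is flanked on both sides by carbinol carbons, C1 and C4. Both C1–C2 and C3–C4 can then be made by adding the two carbons of a propargylic alkyne (C2 and C3, with C7 attached) to the two carbonyl groups of a four-carbon dialdehyde C4–C5–C6–C1, whose trans C5/C6 diol comes from a tartrate.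

## Retrosynthetic reasoning

**O6–Si, C7 ester and acetal (22 ⇐ 21 ⇐ 20 ⇐ 19).** The benzoates cannot pass through organometallic, hydride or alkoxide steps, so they are placed late. The bulky silyl ether on O6 is cut last, under acidic fluoride, so that no alkoxide is formed next to a benzoate. Before that, the C7 benzoate of 21 is disconnected to diol 20, where only one hindered secondary hydroxyl (O4) competes with the primary one. Diol 20 comes from acetal 19 by hydrolysis.

**C5 ester and C1 ether (19 ⇐ 18 ⇐ 17 ⇐ 16).** The C5 benzoate is traced to the C5 alcohol 18 and this to the 4-methoxybenzyl ether 17, which is removable oxidatively without touching silyl ether, acetal or alkene. The methyl ether of 17 is cut to alcohol 16, in which O1 is the only free hydroxyl, so methylation needs no selectivity.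

**C1–H bond (16 ⇐ 15 ⇐ 14).** The C1 configuration is not taken from the ring-forming step. In that step O4 is already bound to titanium when the second carbonyl inserts, so O1 ends on the same metal and must lie on the same face as O4. The target needs O1 and O4 on opposite faces. The C1 carbinol of 16 is therefore disconnected to enone 15, and 15 to the cis alcohol 14. The forward 1,2-reduction must deliver hydride so that O1 ends trans to O6. This detour costs two steps but makes both C1 epimers converge on 15.

**Acetal and two silyl groups (14 ⇐ 13 ⇐ 12).** The six-membered acetal across O4 and O7 in 14 distinguishes O4 from O1. It comes from triol 13, which arises from 12 by loss of the C7 silyl ether and of the C2 silyl group, both silyl groups having done their work in the ring-forming step.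

**C1–C2 and C3–C4 (12 ⇒ 7 + 9, through 10 and 11).** Both bonds that join the alkene to its carbinol neighbours are cut. This is the only disconnection that removes the ring, two stereocentres and the C7 branch in one stroke, and it leaves a tartrate-derived dialdehyde 7 and a three-carbon alkyne 9. The forward reaction has four tasks:
- the alkyne must react first through C3, which the silyl group on C2 secures;
- it must react first at the C4 aldehyde, the one beside the benzyl-type ether;
- it must take the face of that aldehyde that puts O4 trans to O5;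
- the vinyl–titanium bond of 11 must close the ring before a second complex 10 adds.

**Fragments (7 ⇐ 6 ⇐ 5 ⇐ 4 ⇐ 1 + 2 through 3; 9 ⇐ 8).** Dialdehyde 7 is taken back through diol 6 and diester 5 to mono-ether 4, made from diethyl D-tartrate 1 and chloride 2 through stannylene acetal 3. The twofold symmetry of 1 makes the first protection unambiguous, and the two different ethers then distinguish O5 from O6 for the rest of the route. Alkyne 9 is the silyl ether of commercial alcohol 8.

## Alternatives that were turned down

**Alternative 1:** Here the C4–O and C5–O bonds are disconnected back to an aromatic ring. Whole cells expressing toluene dioxygenase would oxidise ethyl benzoate A2 at the ring bond next to the ester to the cis-dihydrodiol A1, ethyl (5S,6R)-5,6-dihydroxycyclohexa-1,3-diene-1-carboxylate.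
- For it: A1 holds all seven carbons (the ester is C7), the C2=C3 alkene, and a second alkene at C1=C6 suited to epoxidation and allylic opening by methanol, which would give the trans 1-OMe/6-OH pair directly. The oxidation is an established biotransformation and the follow-up is conventional.
- Against it: the enzyme gives a cis diol. Mapped on the target, C5 is correct but C4 is epimeric, so the hindered allylic C4 centre must be inverted. The two hydroxyls of A1 must also be differentiated, the diene diol dehydrates easily to a phenol, and fermentation equipment is required.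
- Comparison: this alternative is shorter and rests on precedented steps, so it is stronger on step count and on risk. The chosen strategy offers in its place a purely chemical, convergent union of two small fragments, with the C5/C6 trans pair and its O5/O6 differentiation drawn from the chiral pool at the outset.

**Alternative 2:** Here only C1–C2 is cut. A Lewis acid such as SnCl4 would open the dimethyl acetal of the open-chain precursor A4 to a C1 methoxycarbenium ion. The silicon-bearing alkene carbon C2 captures it with ipso loss of silicon and closes the ring to A3, the 4,6-bis(tert-butyldimethylsilyl) ether of the target.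
- For it: the methyl ether is born in the ring closure, both benzoates are already in place, and A3 is one deprotection from the target. On the endgame it is clearly stronger than the chosen route.
- Against it: ipso attack puts positive charge on C3, which carries an acyloxymethyl group and a siloxy-bearing neighbour and is poorly stabilised. The C1 cation is flanked by an α-siloxy group, and the C5 benzoate carbonyl can trap it as a six-membered dioxanium ion. The C1 configuration is left to ring conformation alone. A4, with a stereodefined Z-vinylsilane and four differentiated oxygens on an open chain, needs a long linear sequence.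
- Comparison: one ring bond and one stereocentre are formed, against two bonds and two stereocentres in the chosen key step. The chosen route pays with a longer endgame but reaches its cyclisation substrate in four steps.

**Alternative 3:** Here C1–C6 is cut. Base would remove a proton from the methoxymethylene carbon C1 of the aldehyde enoate A6, and the extended enolate would attack the C6 aldehyde through C1 to give A5, methyl 4-hydroxy-3-methoxy-5-(4-methoxybenzyloxy)-6-(tert-butyldimethylsilyloxy)cyclohex-1-ene-1-carboxylate.
- For it: the methoxy group and the C7 carbon (as ester) are in place, attack through the α-carbon would give a four-membered ring and so does not compete, and C4 and C5 come from the chiral pool. On oxidation-state economy it is as good as the chosen route.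
- Against it: the enolate carbon C3 carries a β-siloxy leaving group at C4, and the aldehyde has an acidic α-hydrogen at C5 with the same leaving group β to it. Elimination and epimerisation are therefore likely with the strong base required. Both new centres (C1 and C6) must come out trans to their neighbours with nothing to guide them.
- Comparison: the chosen strategy draws C5 and C6 from tartrate, creates only the two carbinol centres that flank the alkene, and works under non-enolising conditions at low temperature.

Key step: step 6

## Route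

Step 1
Reactants: 1 diethyl D-tartrate [diethyl (2S,3S)-2,3-dihydroxybutanedioate]; 2 4-methoxybenzyl chloride
Product: 4 diethyl (2S,3S)-2-hydroxy-3-(4-methoxybenzyloxy)butanedioate, via stannylene acetal 3 (not isolated)
Conditions: Bu2SnO, toluene, reflux (Dean–Stark); then 2, Bu4NI (cat.), toluene, 90 °C
Reagents that add atoms: dibutyltin oxide, CCCC[Sn](=O)CCCC (its atoms stay in intermediate 3 only)
Why: Stannylene-mediated mono-O-alkylation: the tin acetal is alkylated once because the second oxygen stays on tin, and the twofold symmetry of 1 makes the two hydroxyls equivalent; no stereocentre is touched.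

Step 2
Reactants: 4 diethyl (2S,3S)-2-hydroxy-3-(4-methoxybenzyloxy)butanedioate
Product: 5 diethyl (2S,3S)-2-(4-methoxybenzyloxy)-3-(triisopropylsilyloxy)butanedioate
Conditions: TIPSOTf, 2,6-lutidine, CH2Cl2, 0 °C → rt
Reagents that add atoms: triisopropylsilyl trifluoromethanesulfonate, CC(C)[Si](OS(=O)(=O)C(F)(F)F)(C(C)C)C(C)C
Why: Silyl triflate with a hindered base silylates the hindered secondary alcohol; triisopropylsilyl is chosen because it does not chelate, is bulky, migrates slowly and should outlast the later fluoride step.

Step 3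
Reactants: 5 diethyl (2S,3S)-2-(4-methoxybenzyloxy)-3-(triisopropylsilyloxy)butanedioate
Product: 6 (2R,3R)-2-(4-methoxybenzyloxy)-3-(triisopropylsilyloxy)butane-1,4-diol
Conditions: LiBH4, THF, MeOH (2 equiv), 0 °C → rt
Reagents that add atoms: none
Why: Borohydride reduction of both esters to primary alcohols; LiBH4 is mild enough that the ethers and the stereocentres are untouched and silyl migration is not expected (the descriptors change only through CIP priorities).

Step 4
Reactants: 6 (2R,3R)-2-(4-methoxybenzyloxy)-3-(triisopropylsilyloxy)butane-1,4-diol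
Product: 7 (2S,3S)-2-(4-methoxybenzyloxy)-3-(triisopropylsilyloxy)butanedial
Conditions: (COCl)2, DMSO, CH2Cl2, −78 °C; i-Pr2NEt, −78 → −40 °C; cold work-up, used crude at once
Reagents that add atoms: none
Why: Double Swern oxidation; low temperature and a hindered amine limit epimerisation of the two α-alkoxy aldehydes, and immediate use avoids hydration and oligomerisation.

Step 5
Reactants: 8 3-(trimethylsilyl)prop-2-yn-1-ol
Product: 9 tert-butyldimethyl{[3-(trimethylsilyl)prop-2-yn-1-yl]oxy}silane
Conditions: TBSCl, imidazole, CH2Cl2, rt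
Reagents that add atoms: tert-butyldimethylsilyl chloride, CC(C)(C)[Si](C)(C)Cl
Why: Standard silylation of a primary alcohol; a silyl ether is a poor leaving group, so the later titanium complex should not eliminate it to an allenyl species.

Step 6
Reactants: 9 tert-butyldimethyl{[3-(trimethylsilyl)prop-2-yn-1-yl]oxy}silane; 7 (2S,3S)-2-(4-methoxybenzyloxy)-3-(triisopropylsilyloxy)butanedial
Product: 12 (1S,4S,5R,6R)-3-[(tert-butyldimethylsilyloxy)methyl]-5-(4-methoxybenzyloxy)-6-(triisopropylsilyloxy)-2-(trimethylsilyl)cyclohex-2-ene-1,4-diol, via titanacyclopropene 10 (not isolated), via oxatitanacyclopentene 11 (not isolated)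
Conditions: Ti(O-i-Pr)4, 9, i-PrMgCl (2 equiv), Et2O, −78 → −50 °C; cannulated into 7 + MgBr2·OEt2, Et2O/CH2Cl2, −78 → −20 °C; aq. NH4Cl
Reagents that add atoms: titanium tetraisopropoxide, CC(C)O[Ti](OC(C)C)(OC(C)C)OC(C)C (its atoms stay in intermediates 10 and 11 only)
Why: Proposed new method: reduction of Ti(O-i-Pr)4 by two equivalents of i-PrMgCl leaves a propene complex of divalent titanium in which alkyne 9 displaces propene to give titanacyclopropene 10; its Ti–C3 bond inserts the aldehyde of 7 that lies beside the OPMB group (C3–C4 bond, oxatitanacyclopentene 11), and the surviving Ti–C2 bond, held cis to C4 by the metallacycle, then inserts the second aldehyde (C1–C2 bond). The closest known reaction type is the stepwise addition of such alkyne–titanium complexes, acting as vicinal vinyl dianions, to two separate carbonyl compounds; new here is that both carbonyl groups belong to one molecule, so the second addition closes a carbocycle. The cyclohexene closes in a 6-exo-trig mode (the C1=O bond is exocyclic to the forming ring), and the cis geometry of C2=C3 follows from retention at both titanium–carbon bonds. Which alkyne carbon reacts first is decided by silicon, since silyl alkyne complexes add through the carbon remote from silicon and keep the α-silyl carbon–titanium bond. Which aldehyde reacts first rests on MgBr2 chelation between the C4 carbonyl and the α-OPMB oxygen and on the bulk of the non-chelating α-OTIPS group at the other carbonyl; because the PMB oxygen is also β to the C1 carbonyl, the silyl bulk is the safer discriminator. C4 is set by Cram-chelate addition anti to the C6 substituent on the five-membered chelate, which puts 4-OH trans to 5-OPMB (4S). C1 is set by the titanium tether: O1 and O4 end on the same metal in a boat-like bicyclic transition state, so 1-OH is expected cis to 4-OH and hence cis to 6-OTIPS (1S in 12), not trans; this centre is reset in steps 9 and 10, so either outcome is tolerated. Inverse addition of 10 to 7 at −78 °C keeps a second complex from adding to the free aldehyde of 11 before the ring closes.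

Step 7
Reactants: 12 (1S,4S,5R,6R)-3-[(tert-butyldimethylsilyloxy)methyl]-5-(4-methoxybenzyloxy)-6-(triisopropylsilyloxy)-2-(trimethylsilyl)cyclohex-2-ene-1,4-diol
Product: 13 (1R,4S,5R,6R)-3-(hydroxymethyl)-5-(4-methoxybenzyloxy)-6-(triisopropylsilyloxy)cyclohex-2-ene-1,4-diol
Conditions: TBAF (3 equiv), THF, 0 °C → rt, short reaction time
Reagents that add atoms: none
Why: Fluoride cleaves the primary silyl ether quickly; the freed C7 alkoxide lies cis to the C2 trimethylsilyl group and removes it by a Brook-type 1,4 carbon-to-oxygen silyl shift through a five-membered silicate, with protonation at C2 (hydroxyl-assisted protodesilylation of a vinylsilane). The flanked secondary triisopropylsilyl ether reacts much more slowly at this temperature.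

Step 8
Reactants: 13 (1R,4S,5R,6R)-3-(hydroxymethyl)-5-(4-methoxybenzyloxy)-6-(triisopropylsilyloxy)cyclohex-2-ene-1,4-diol
Product: 14 (1R,4S,5R,6R)-4,7-O-isopropylidene derivative of 13 (six-membered acetonide across O4 and O7; free 1-OH cis to 6-OTIPS)
Conditions: 2,2-dimethoxypropane, PPTS (cat.), CH2Cl2, rt
Reagents that add atoms: 2,2-dimethoxypropane, COC(C)(C)OC
Why: Acid-catalysed acetal exchange; only O4 and O7 form a 1,3-diol that can close a six-membered acetonide, so O1 is left as the only free hydroxyl.

Step 9
Reactants: 14 (1R,4S,5R,6R)-4,7-O-isopropylidene-3-(hydroxymethyl)-5-(4-methoxybenzyloxy)-6-(triisopropylsilyloxy)cyclohex-2-ene-1,4-diol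
Product: 15 (4S,5R,6S)-4,7-O-isopropylidene-4-hydroxy-3-(hydroxymethyl)-5-(4-methoxybenzyloxy)-6-(triisopropylsilyloxy)cyclohex-2-en-1-one (enone, C1 ketone)
Conditions: Dess–Martin periodinane, NaHCO3, CH2Cl2, 0 °C → rt
Reagents that add atoms: none
Why: Dess–Martin oxidation of the allylic alcohol under buffered, near-neutral conditions that spare acetonide, benzyl-type ether and silyl ether and avoid β-elimination of the C5 ether; it erases the C1 configuration so that either epimer from step 6 converges.

Step 10
Reactants: 15 (4S,5R,6S)-4,7-O-isopropylidene-4-hydroxy-3-(hydroxymethyl)-5-(4-methoxybenzyloxy)-6-(triisopropylsilyloxy)cyclohex-2-en-1-one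
Product: 16 (1S,4S,5R,6R)-4,7-O-isopropylidene-3-(hydroxymethyl)-5-(4-methoxybenzyloxy)-6-(triisopropylsilyloxy)cyclohex-2-ene-1,4-diol (free 1-OH trans to 6-OTIPS)
Conditions: NaBH4, CeCl3·7H2O, MeOH, −78 °C
Reagents that add atoms: none
Why: Luche 1,2-reduction; in the half-chair with the 4,5,6-substituents equatorial, hydride should enter axially, anti to the axial hydrogen on C6, giving the pseudo-equatorial alcohol trans to O6 (1S), the usual outcome for all-trans 6-alkoxycyclohex-2-enones.

Step 11
Reactants: 16 (1S,4S,5R,6R)-4,7-O-isopropylidene-3-(hydroxymethyl)-5-(4-methoxybenzyloxy)-6-(triisopropylsilyloxy)cyclohex-2-ene-1,4-diol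
Product: 17 (1S,4S,5R,6R)-4,7-O-isopropylidene-3-(hydroxymethyl)-1-methoxy-5-(4-methoxybenzyloxy)-6-(triisopropylsilyloxy)cyclohex-2-en-4-ol (1-O-methyl ether of 16)
Conditions: NaH, MeI, THF/DMF, 0 °C → rt
Reagents that add atoms: iodomethane, CI
Why: Williamson methylation of the only free hydroxyl; the trans triisopropylsilyl ether migrates too slowly to interfere, and no C–O bond at a stereocentre is broken.

Step 12
Reactants: 17 1-O-methyl ether of 16
Product: 18 (1S,4S,5R,6S)-4,7-O-isopropylidene-3-(hydroxymethyl)-1-methoxy-6-(triisopropylsilyloxy)cyclohex-2-ene-4,5-diol (free 5-OH)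
Conditions: DDQ, CH2Cl2/pH 7 buffer, 0 °C
Reagents that add atoms: none
Why: Oxidative cleavage of the 4-methoxybenzyl ether through its benzylic cation; the buffer protects the acetonide, and the simple allylic methyl ether and the alkene are oxidised far more slowly.

Step 13
Reactants: 18 (1S,4S,5R,6S)-4,7-O-isopropylidene-3-(hydroxymethyl)-1-methoxy-6-(triisopropylsilyloxy)cyclohex-2-ene-4,5-diol
Product: 19 (1S,4S,5R,6R)-5-benzoate of 18 (4,7-acetonide, 1-OMe, 6-OTIPS)
Conditions: BzCl, pyridine, DMAP (cat.), CH2Cl2, rt
Reagents that add atoms: benzoyl chloride, O=C(Cl)c1ccccc1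
Why: DMAP-catalysed acylation of the single free, hindered secondary hydroxyl; no other nucleophilic site is present.

Step 14
Reactants: 19 5-benzoate of 18
Product: 20 (1S,4S,5R,6R)-5-(benzoyloxy)-3-(hydroxymethyl)-1-methoxy-6-(triisopropylsilyloxy)cyclohex-2-en-4-ol (4,7-diol)
Conditions: AcOH/THF/H2O, 40 °C
Reagents that add atoms: none
Why: Mild aqueous acid hydrolyses the six-membered acetonide; silyl ether, benzoate and allylic methyl ether are stable, and acid keeps the C5 benzoate from migrating.

Step 15
Reactants: 20 (1S,4S,5R,6R)-5-(benzoyloxy)-3-(hydroxymethyl)-1-methoxy-6-(triisopropylsilyloxy)cyclohex-2-en-4-ol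
Product: 21 (1S,4S,5R,6R)-5-(benzoyloxy)-3-(benzoyloxymethyl)-1-methoxy-6-(triisopropylsilyloxy)cyclohex-2-en-4-ol
Conditions: BzCl (1.05 equiv), 2,4,6-collidine, CH2Cl2, −40 → 0 °C
Reagents that add atoms: benzoyl chloride, O=C(Cl)c1ccccc1
Why: The primary allylic hydroxyl is acylated far faster than the secondary C4 hydroxyl, which is flanked by C3 and the C5 benzoate; low temperature and a weak base suppress diacylation and acyl migration.

Step 16
Reactants: 21 (1S,4S,5R,6R)-5-(benzoyloxy)-3-(benzoyloxymethyl)-1-methoxy-6-(triisopropylsilyloxy)cyclohex-2-en-4-ol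
Product: 22 target, [(3S,4R,5R,6S)-5-(benzoyloxy)-4,6-dihydroxy-3-methoxycyclohex-1-en-1-yl]methyl benzoate (1S,4S,5R,6R on the positional labels)
Conditions: HF·pyridine, THF/pyridine, 0 °C → rt
Reagents that add atoms: none
Why: Acidic fluoride cleaves the silyl ether without forming an alkoxide, so neither benzoate should migrate; no stereocentre is touched.

## Compound list

1 | diethyl D-tartrate, diethyl (2S,3S)-2,3-dihydroxybutanedioate | CCOC(=O)[C@@H](O)[C@H](O)C(=O)OCC | starting material
2 | 4-methoxybenzyl chloride | COc1ccc(CCl)cc1 | starting material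
3 | diethyl (4S,5S)-2,2-dibutyl-1,3,2-dioxastannolane-4,5-dicarboxylate (stannylene acetal) | CCOC(=O)[C@H]1O[Sn](CCCC)(CCCC)O[C@@H]1C(=O)OCC | intermediate
4 | diethyl (2S,3S)-2-hydroxy-3-(4-methoxybenzyloxy)butanedioate | CCOC(=O)[C@@H](O)[C@H](OCc1ccc(OC)cc1)C(=O)OCC | intermediate
5 | diethyl (2S,3S)-2-(4-methoxybenzyloxy)-3-(triisopropylsilyloxy)butanedioate | CCOC(=O)[C@@H](OCc1ccc(OC)cc1)[C@H](O[Si](C(C)C)(C(C)C)C(C)C)C(=O)OCC | intermediate
6 | (2R,3R)-2-(4-methoxybenzyloxy)-3-(triisopropylsilyloxy)butane-1,4-diol | OC[C@@H](OCc1ccc(OC)cc1)[C@H](O[Si](C(C)C)(C(C)C)C(C)C)CO | intermediate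
7 | (2S,3S)-2-(4-methoxybenzyloxy)-3-(triisopropylsilyloxy)butanedial | O=C[C@@H](OCc1ccc(OC)cc1)[C@H](O[Si](C(C)C)(C(C)C)C(C)C)C=O | intermediate
8 | 3-(trimethylsilyl)prop-2-yn-1-ol | C[Si](C)(C)C#CCO | starting material
9 | tert-butyldimethyl{[3-(trimethylsilyl)prop-2-yn-1-yl]oxy}silane | C[Si](C)(C)C#CCO[Si](C)(C)C(C)(C)C | intermediate
10 | 2-[(tert-butyldimethylsilyloxy)methyl]-1,1-di(propan-2-yloxy)-3-(trimethylsilyl)titanacycloprop-2-ene (alkyne complex of 9) | CC(C)O[Ti]1(OC(C)C)C(CO[Si](C)(C)C(C)(C)C)=C1[Si](C)(C)C | intermediate
11 | 4-[(tert-butyldimethylsilyloxy)methyl]-5-[(1S,2S)-1-(4-methoxybenzyloxy)-3-oxo-2-(triisopropylsilyloxy)propyl]-2,2-di(propan-2-yloxy)-3-(trimethylsilyl)-1-oxa-2-titanacyclopent-3-ene (4S,5S,6S on the positional labels) | CC(C)O[Ti]1(OC(C)C)O[C@H]([C@@H](OCc2ccc(OC)cc2)[C@H](O[Si](C(C)C)(C(C)C)C(C)C)C=O)C(CO[Si](C)(C)C(C)(C)C)=C1[Si](C)(C)C | intermediate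
12 | (1S,4S,5R,6R)-3-[(tert-butyldimethylsilyloxy)methyl]-5-(4-methoxybenzyloxy)-6-(triisopropylsilyloxy)-2-(trimethylsilyl)cyclohex-2-ene-1,4-diol (1-OH cis to 4-OH and to 6-OTIPS) | O[C@@H]1C([Si](C)(C)C)=C(CO[Si](C)(C)C(C)(C)C)[C@H](O)[C@@H](OCc2ccc(OC)cc2)[C@@H]1O[Si](C(C)C)(C(C)C)C(C)C | intermediate
13 | (1R,4S,5R,6R)-3-(hydroxymethyl)-5-(4-methoxybenzyloxy)-6-(triisopropylsilyloxy)cyclohex-2-ene-1,4-diol | O[C@@H]1C=C(CO)[C@H](O)[C@@H](OCc2ccc(OC)cc2)[C@@H]1O[Si](C(C)C)(C(C)C)C(C)C | intermediate
14 | (1R,4S,5R,6R)-4,7-O-isopropylidene-3-(hydroxymethyl)-5-(4-methoxybenzyloxy)-6-(triisopropylsilyloxy)cyclohex-2-ene-1,4-diol | O[C@@H]1C=C2COC(C)(C)O[C@@H]2[C@@H](OCc3ccc(OC)cc3)[C@@H]1O[Si](C(C)C)(C(C)C)C(C)C | intermediate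
15 | (4S,5R,6S)-4,7-O-isopropylidene-4-hydroxy-3-(hydroxymethyl)-5-(4-methoxybenzyloxy)-6-(triisopropylsilyloxy)cyclohex-2-en-1-one | O=C1C=C2COC(C)(C)O[C@@H]2[C@@H](OCc3ccc(OC)cc3)[C@@H]1O[Si](C(C)C)(C(C)C)C(C)C | intermediate
16 | (1S,4S,5R,6R)-4,7-O-isopropylidene-3-(hydroxymethyl)-5-(4-methoxybenzyloxy)-6-(triisopropylsilyloxy)cyclohex-2-ene-1,4-diol (1-OH trans to 6-OTIPS) | O[C@H]1C=C2COC(C)(C)O[C@@H]2[C@@H](OCc3ccc(OC)cc3)[C@@H]1O[Si](C(C)C)(C(C)C)C(C)C | intermediate
17 | (1S,4S,5R,6R)-4,7-O-isopropylidene-3-(hydroxymethyl)-1-methoxy-5-(4-methoxybenzyloxy)-6-(triisopropylsilyloxy)cyclohex-2-en-4-ol | CO[C@H]1C=C2COC(C)(C)O[C@@H]2[C@@H](OCc3ccc(OC)cc3)[C@@H]1O[Si](C(C)C)(C(C)C)C(C)C | intermediate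
18 | (1S,4S,5R,6S)-4,7-O-isopropylidene-3-(hydroxymethyl)-1-methoxy-6-(triisopropylsilyloxy)cyclohex-2-ene-4,5-diol | CO[C@H]1C=C2COC(C)(C)O[C@@H]2[C@@H](O)[C@@H]1O[Si](C(C)C)(C(C)C)C(C)C | intermediate
19 | (1S,4S,5R,6R)-5-(benzoyloxy)-4,7-O-isopropylidene-3-(hydroxymethyl)-1-methoxy-6-(triisopropylsilyloxy)cyclohex-2-en-4-ol | CO[C@H]1C=C2COC(C)(C)O[C@@H]2[C@@H](OC(=O)c3ccccc3)[C@@H]1O[Si](C(C)C)(C(C)C)C(C)C | intermediate
20 | (1S,4S,5R,6R)-5-(benzoyloxy)-3-(hydroxymethyl)-1-methoxy-6-(triisopropylsilyloxy)cyclohex-2-en-4-ol | CO[C@H]1C=C(CO)[C@H](O)[C@@H](OC(=O)c2ccccc2)[C@@H]1O[Si](C(C)C)(C(C)C)C(C)C | intermediate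
21 | (1S,4S,5R,6R)-5-(benzoyloxy)-3-(benzoyloxymethyl)-1-methoxy-6-(triisopropylsilyloxy)cyclohex-2-en-4-ol | CO[C@H]1C=C(COC(=O)c2ccccc2)[C@H](O)[C@@H](OC(=O)c2ccccc2)[C@@H]1O[Si](C(C)C)(C(C)C)C(C)C | intermediate
22 | [(3S,4R,5R,6S)-5-(benzoyloxy)-4,6-dihydroxy-3-methoxycyclohex-1-en-1-yl]methyl benzoate | CO[C@H]1C=C(COC(=O)c2ccccc2)[C@H](O)[C@@H](OC(=O)c2ccccc2)[C@@H]1O | target

## Step count and least certain steps

Total: 16 steps. Longest linear sequence: 15 steps (steps 1–4 and 6–16 from 1); step 5 is the one-step side branch.

**Step 6 (key step, proposed new method).** Several processes can defeat it: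
- The sequence may stop at 11, because the titanium alkoxide on O4 can add to the free aldehyde as a five-membered lactolate and the α-silyl vinyl–titanium bond is a weak nucleophile.
- The first addition may occur at the wrong aldehyde, which leads to a constitutional isomer.
- Facial selectivity at C4 may be low or reversed, because isopropoxytitanium centres chelate weakly and the outcome leans on the added MgBr2.
- Two complexes may add, one to each aldehyde.
- The complex 10 may lose silyloxide to give an allenyltitanium.

The fallback uses known reactions only, sets out from 7 and comes back to the route at 15. The alkenylmagnesium reagent from 2-bromoallyl tert-butyldimethylsilyl ether (t-BuLi, then MgBr2·OEt2) is added under chelation control to the OPMB-flanked aldehyde of 7. The alkoxide closes on the second aldehyde and masks it, giving 5-[3-(tert-butyldimethylsilyloxy)prop-1-en-2-yl]-4-(4-methoxybenzyloxy)-3-(triisopropylsilyloxy)oxolan-2-ol F1. Excess vinylmagnesium bromide opens the lactol to 2-[(tert-butyldimethylsilyloxy)methyl]-4-(4-methoxybenzyloxy)-5-(triisopropylsilyloxy)octa-1,7-diene-3,6-diol F2 as a C1-epimer mixture. Ring-closing metathesis with the second-generation Grubbs catalyst forms C2=C3 and gives 3-[(tert-butyldimethylsilyloxy)methyl]-5-(4-methoxybenzyloxy)-6-(triisopropylsilyloxy)cyclohex-2-ene-1,4-diol F3. TBAF at 0 °C frees C7–OH to give the C1-epimeric triol F4, acetonide formation as in step 8 gives the C1-epimeric acetonide F5, and Dess–Martin oxidation converges both epimers on 15.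

**Step 4.** The likely failure is epimerisation at the two α-alkoxy carbons during amine treatment, or hydration and oligomerisation of the dialdehyde on handling. The fallback sets out from 5 and comes back at 7: direct half-reduction of both esters with i-Bu2AlH in toluene at −78 °C, Rochelle-salt work-up in the cold and immediate use, which avoids the diol and any amine base. No compound outside the list is made (F0).

**Step 7.** The likely failure is loss of the triisopropylsilyl group, or its shift from O6 to the cis O1, if the C–Si cleavage needs longer exposure to basic fluoride. The fallback avoids fluoride, sets out from 12 and comes back at 13. PPTS in MeOH removes only the primary silyl ether to give (1S,4S,5R,6R)-3-(hydroxymethyl)-5-(4-methoxybenzyloxy)-6-(triisopropylsilyloxy)-2-(trimethylsilyl)cyclohex-2-ene-1,4-diol F6. Catalytic KO-t-Bu in wet THF then triggers the 1,4 carbon-to-oxygen silyl shift and protonation, and aqueous work-up gives 13.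

**Step 10.** The likely failure is poor facial selectivity of hydride delivery if the bulky silyloxy group forces the ring into the all-axial conformer, which would return the cis alcohol. The fallback does not use the ketone; it sets out from 14 and comes back at 16. Mitsunobu inversion with 4-nitrobenzoic acid, PPh3 and DIAD gives the inverted 1-O-(4-nitrobenzoyl) ester F7 of 16, and K2CO3 in MeOH frees 16.

**Step 15.** The likely failure is over-acylation at O4, or acyl migration from O5 to O4 under the basic acylation conditions. The fallback sets out from 20 and comes back at 21: Mitsunobu esterification with benzoic acid, PPh3 and DIAD at 0 °C, which activates only the unhindered primary alcohol and uses no amine base. No compound outside the list is made (F0).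

## Further compounds

F1 | step 6 | 5-[3-(tert-butyldimethylsilyloxy)prop-1-en-2-yl]-4-(4-methoxybenzyloxy)-3-(triisopropylsilyloxy)oxolan-2-ol (anomers) | OC1O[C@@H](C(=C)CO[Si](C)(C)C(C)(C)C)[C@@H](OCc2ccc(OC)cc2)[C@@H]1O[Si](C(C)C)(C(C)C)C(C)C
F2 | step 6 | 2-[(tert-butyldimethylsilyloxy)methyl]-4-(4-methoxybenzyloxy)-5-(triisopropylsilyloxy)octa-1,7-diene-3,6-diol (C1 epimers) | C=C(CO[Si](C)(C)C(C)(C)C)[C@H](O)[C@@H](OCc1ccc(OC)cc1)[C@H](O[Si](C(C)C)(C(C)C)C(C)C)C(O)C=C
F3 | step 6 | 3-[(tert-butyldimethylsilyloxy)methyl]-5-(4-methoxybenzyloxy)-6-(triisopropylsilyloxy)cyclohex-2-ene-1,4-diol (C1 epimers) | OC1C=C(CO[Si](C)(C)C(C)(C)C)[C@H](O)[C@@H](OCc2ccc(OC)cc2)[C@@H]1O[Si](C(C)C)(C(C)C)C(C)C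
F4 | step 6 | 3-(hydroxymethyl)-5-(4-methoxybenzyloxy)-6-(triisopropylsilyloxy)cyclohex-2-ene-1,4-diol (C1 epimers) | OC1C=C(CO)[C@H](O)[C@@H](OCc2ccc(OC)cc2)[C@@H]1O[Si](C(C)C)(C(C)C)C(C)C
F5 | step 6 | 4,7-O-isopropylidene-3-(hydroxymethyl)-5-(4-methoxybenzyloxy)-6-(triisopropylsilyloxy)cyclohex-2-ene-1,4-diol (C1 epimers) | OC1C=C2COC(C)(C)O[C@@H]2[C@@H](OCc3ccc(OC)cc3)[C@@H]1O[Si](C(C)C)(C(C)C)C(C)C
F0 | step 4 | none | none
F6 | step 7 | (1S,4S,5R,6R)-3-(hydroxymethyl)-5-(4-methoxybenzyloxy)-6-(triisopropylsilyloxy)-2-(trimethylsilyl)cyclohex-2-ene-1,4-diol | O[C@@H]1C([Si](C)(C)C)=C(CO)[C@H](O)[C@@H](OCc2ccc(OC)cc2)[C@@H]1O[Si](C(C)C)(C(C)C)C(C)C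
F7 | step 10 | 1-O-(4-nitrobenzoyl) ester of 16 | O=C(O[C@H]1C=C2COC(C)(C)O[C@@H]2[C@@H](OCc3ccc(OC)cc3)[C@@H]1O[Si](C(C)C)(C(C)C)C(C)C)c4ccc(cc4)[N+](=O)[O-]
F0 | step 15 | none | none
A1 | alternative 1 | ethyl (5S,6R)-5,6-dihydroxycyclohexa-1,3-diene-1-carboxylate | CCOC(=O)C1=CC=C[C@H](O)[C@@H]1O
A2 | alternative 1 | ethyl benzoate | CCOC(=O)c1ccccc1
A3 | alternative 2 | 4,6-bis(tert-butyldimethylsilyl) ether of the target | CO[C@H]1C=C(COC(=O)c2ccccc2)[C@H](O[Si](C)(C)C(C)(C)C)[C@@H](OC(=O)c2ccccc2)[C@@H]1O[Si](C)(C)C(C)(C)C
A4 | alternative 2 | open-chain dimethyl acetal with a Z-vinylsilane: 5-(benzoyloxy)-3-(benzoyloxymethyl)-4,6-bis(tert-butyldimethylsilyloxy)-7,7-dimethoxy-2-(trimethylsilyl) chain C2=C3–C4–C5–C6–C1 | COC(OC)[C@@H](O[Si](C)(C)C(C)(C)C)[C@H](OC(=O)c1ccccc1)[C@@H](O[Si](C)(C)C(C)(C)C)/C(COC(=O)c1ccccc1)=C\[Si](C)(C)C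
A5 | alternative 3 | methyl 4-hydroxy-3-methoxy-5-(4-methoxybenzyloxy)-6-(tert-butyldimethylsilyloxy)cyclohex-1-ene-1-carboxylate | CO[C@H]1C=C(C(=O)OC)[C@H](O[Si](C)(C)C(C)(C)C)[C@@H](OCc2ccc(OC)cc2)[C@@H]1O
A6 | alternative 3 | methyl (E)-4-methoxy-2-[1-(tert-butyldimethylsilyloxy)-2-(4-methoxybenzyloxy)-3-oxopropyl]but-2-enoate | COC/C=C(C(=O)OC)\[C@H](O[Si](C)(C)C(C)(C)C)[C@@H](OCc1ccc(OC)cc1)C=O
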